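The CH2CH2 bridge from C5 of ring A to ring B is read as a reduced acetylene. Ring A is the central ring (C1 OMe, C2 CH2Ar, C3 OH, C5 bridge) and ring B is the 2-hydroxyphenyl ring, so both hang on one two-carbon linchpin. In one pot, ethynyltrimethylsilane is coupled first with 1-(benzyloxy)-2-iodobenzene and, after fluoride unmasking, with a ring A aryl triflate, forming both aryl–alkyne bonds of a diarylalkyne. The precursor is the symmetric 4-[4-(benzyloxy)benzyl]-3,5-dimethoxyphenyl triflate, made from 4-hydroxy-2,6-dimethoxybenzaldehyde, whose CHO and OH already mark C2 and C5 of ring A. Hydrogenation and monodemethylation of one of two equivalent methyl ethers then give the target.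

Key step: step 5

Remark: the target has no stereocentre and is achiral, so no enantiocontrol is needed. The only stereocentre on the route, the carbinol carbon of 5, is formed racemic and is removed in step 3.

Step 1
Reactants: 1 4-hydroxy-2,6-dimethoxybenzaldehyde
Product: 2 4-formyl-3,5-dimethoxyphenyl trifluoromethanesulfonate
Conditions: Tf2O, pyridine, CH2Cl2, 0 °C
Reagents that add atoms: trifluoromethanesulfonic anhydride, O=S(=O)(OS(=O)(=O)C(F)(F)F)C(F)(F)F
Why: O-sulfonylation of a phenol (aryl triflate formation); the para-formyl phenol is acidic and should be triflated cleanly at 0 °C, the aldehyde and methyl ethers being inert to Tf2O/pyridine.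

Step 2
Reactants: 2 4-formyl-3,5-dimethoxyphenyl trifluoromethanesulfonate; 3 1-(benzyloxy)-4-bromobenzene
Product: 5 4-{[4-(benzyloxy)phenyl](hydroxy)methyl}-3,5-dimethoxyphenyl trifluoromethanesulfonate (racemic), via [4-(benzyloxy)phenyl]magnesium bromide 4 (not isolated)
Conditions: 3, Mg, THF, 40 °C; solution decanted from Mg, added to 2, THF, −78 → 0 °C; aq NH4Cl
Reagents that add atoms: none
Why: Grignard 1,2-addition to an aldehyde; at low temperature addition to the formyl group (activated by the para-triflate and by chelation to the ortho-methoxy groups) should be far faster than attack at the sulfonyl sulfur of the aryl triflate, which couples with Grignard reagents only under Ni or Pd catalysis, and the new carbinol centre is formed racemic because it is removed in step 3.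

Step 3
Reactants: 5 4-{[4-(benzyloxy)phenyl](hydroxy)methyl}-3,5-dimethoxyphenyl trifluoromethanesulfonate
Product: 6 4-[4-(benzyloxy)benzyl]-3,5-dimethoxyphenyl trifluoromethanesulfonate
Conditions: Et3SiH, TFA, CH2Cl2, 0 °C → rt
Reagents that add atoms: none
Why: Ionic hydrogenation (silane/acid deoxygenation of a diarylcarbinol); the doubly benzylic cation, stabilised by the 4-benzyloxyphenyl ring and the two ortho-methoxy groups, should be trapped by hydride from Et3SiH, while the aryl triflate, the aryl benzyl ether and the methyl ethers tolerate TFA at this temperature.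

Step 4
Reactants: 7 2-iodophenol
Product: 8 1-(benzyloxy)-2-iodobenzene
Conditions: BnBr, K2CO3, acetone, reflux
Reagents that add atoms: benzyl bromide, BrCc1ccccc1
Why: Williamson ether synthesis; the phenoxide is alkylated by the benzylic bromide and the aryl iodide is inert to these conditions.

Step 5
Reactants: 8 1-(benzyloxy)-2-iodobenzene; 9 ethynyltrimethylsilane; 6 4-[4-(benzyloxy)benzyl]-3,5-dimethoxyphenyl trifluoromethanesulfonate
Product: 12 2-[4-(benzyloxy)benzyl]-5-{[2-(benzyloxy)phenyl]ethynyl}-1,3-dimethoxybenzene, via {[2-(benzyloxy)phenyl]ethynyl}trimethylsilane 10 (not isolated), via 1-(benzyloxy)-2-ethynylbenzene 11 (not isolated)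
Conditions: 8, 9, PdCl2(PPh3)2 (cat.), CuI (cat.), Et3N, DMF (degassed), rt; excess 9 purged with argon; then 6, CsF, 80 °C
Reagents that add atoms: none
Why: Pd(0) inserts into the C–I bond of 8 at room temperature, the copper acetylide of 9 transmetalates and reductive elimination gives silylalkyne 10; CsF then removes the silyl group (terminal alkyne 11, with triethylammonium as proton source), and on warming Pd(0) inserts into the C5–OTf bond of 6 so that a second Sonogashira cycle gives 12. The closest known reaction type is the one-pot sequential Sonogashira/desilylation/Sonogashira synthesis of unsymmetrical diarylalkynes from a silylacetylene and two different aryl electrophiles. No ring is closed and no stereocentre is formed. The step needs each alkyne terminus to react once and only with its own partner: this is secured by the silyl group, which masks the second terminus until fluoride is added, by purging surplus 9 before unmasking, and by the reactivity gap between the aryl iodide (rt) and the aryl triflate (80 °C), 8 being fully consumed before 6 is added. The benzyl ether on ring B keeps the ortho oxygen from cyclising onto the alkyne to a benzofuran, exclusion of oxygen suppresses oxidative alkyne dimerisation, and the iodide liberated in the first stage should assist the coupling of the unhindered triflate.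

Step 6
Reactants: 12 2-[4-(benzyloxy)benzyl]-5-{[2-(benzyloxy)phenyl]ethynyl}-1,3-dimethoxybenzene
Product: 14 2-{2-[4-(4-hydroxybenzyl)-3,5-dimethoxyphenyl]ethyl}phenol, via 2-[4-(benzyloxy)benzyl]-5-{2-[2-(benzyloxy)phenyl]ethyl}-1,3-dimethoxybenzene 13 (not isolated)
Conditions: H2 (1 atm), 10% Pd/C, EtOAc–MeOH, rt (12 first filtered through silica to remove Cu, iodide and phosphine residues)
Reagents that add atoms: none
Why: Heterogeneous catalytic hydrogenation; the alkyne should be saturated first to the CH2CH2 bridge (13) and the two aryl benzyl ethers then cleaved by hydrogenolysis, while the methyl ethers and the diarylmethane CH2 are stable to Pd/C and H2.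

Step 7
Reactants: 14 2-{2-[4-(4-hydroxybenzyl)-3,5-dimethoxyphenyl]ethyl}phenol
Product: 15 5-[2-(2-hydroxyphenyl)ethyl]-2-(4-hydroxybenzyl)-3-methoxyphenol (target)
Conditions: NaSEt (5 equiv), DMF, 140 °C; aq HCl
Reagents that add atoms: none
Why: Nucleophilic (SN2) O-demethylation of an aryl methyl ether by thiolate; the two methoxy groups of ring A are equivalent by symmetry, so either cleavage gives 15, and the reaction should stop after one cleavage because the ring A phenoxide makes the remaining aryloxide a much poorer leaving group, as in the monodemethylation of resorcinol dimethyl ethers (excess thiolate covers deprotonation of the two phenols on the outer rings).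

Compound list
1 | 4-hydroxy-2,6-dimethoxybenzaldehyde | COc1cc(O)cc(OC)c1C=O | starting material
2 | 4-formyl-3,5-dimethoxyphenyl trifluoromethanesulfonate | COc1cc(OS(=O)(=O)C(F)(F)F)cc(OC)c1C=O | intermediate
3 | 1-(benzyloxy)-4-bromobenzene | Brc1ccc(OCc2ccccc2)cc1 | starting material
4 | [4-(benzyloxy)phenyl]magnesium bromide | Br[Mg]c1ccc(OCc2ccccc2)cc1 | intermediate
5 | 4-{[4-(benzyloxy)phenyl](hydroxy)methyl}-3,5-dimethoxyphenyl trifluoromethanesulfonate (racemic) | COc1cc(OS(=O)(=O)C(F)(F)F)cc(OC)c1C(O)c1ccc(OCc2ccccc2)cc1 | intermediate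
6 | 4-[4-(benzyloxy)benzyl]-3,5-dimethoxyphenyl trifluoromethanesulfonate | COc1cc(OS(=O)(=O)C(F)(F)F)cc(OC)c1Cc1ccc(OCc2ccccc2)cc1 | intermediate
7 | 2-iodophenol | Oc1ccccc1I | starting material
8 | 1-(benzyloxy)-2-iodobenzene | Ic1ccccc1OCc1ccccc1 | intermediate
9 | ethynyltrimethylsilane | C#C[Si](C)(C)C | starting material
10 | {[2-(benzyloxy)phenyl]ethynyl}trimethylsilane | C[Si](C)(C)C#Cc1ccccc1OCc1ccccc1 | intermediate
11 | 1-(benzyloxy)-2-ethynylbenzene | C#Cc1ccccc1OCc1ccccc1 | intermediate
12 | 2-[4-(benzyloxy)benzyl]-5-{[2-(benzyloxy)phenyl]ethynyl}-1,3-dimethoxybenzene | COc1cc(C#Cc2ccccc2OCc2ccccc2)cc(OC)c1Cc1ccc(OCc2ccccc2)cc1 | intermediate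
13 | 2-[4-(benzyloxy)benzyl]-5-{2-[2-(benzyloxy)phenyl]ethyl}-1,3-dimethoxybenzene | COc1cc(CCc2ccccc2OCc2ccccc2)cc(OC)c1Cc1ccc(OCc2ccccc2)cc1 | intermediate
14 | 2-{2-[4-(4-hydroxybenzyl)-3,5-dimethoxyphenyl]ethyl}phenol | COc1cc(CCc2ccccc2O)cc(OC)c1Cc1ccc(O)cc1 | intermediate
15 | 5-[2-(2-hydroxyphenyl)ethyl]-2-(4-hydroxybenzyl)-3-methoxyphenol | COc1cc(CCc2ccccc2O)cc(O)c1Cc1ccc(O)cc1 | target

Total step count: 7
Longest linear sequence: 6 steps (steps 1, 2, 3, 5, 6, 7; 1 → 2 → 5 → 6 → 12 → 14 → 15)

Steps most likely to fail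

Step 5. Oxidative addition into the ring A C–OTf bond may be slow. The unmasked alkyne could then dimerise oxidatively, fluoride could cleave the S–O bond of the triflate, or residual first-stage partners could scramble into symmetrical diarylalkynes. The fallback reverses the order of bond formation and gives up the one-pot operation; it sets out from 6 and comes back at 12. Triflate 6 is coupled with an excess of 9 (PdCl2(PPh3)2, CuI, Et3N, DMF, 80 °C, sealed vessel), where alkyne dimerisation costs nothing, to give ({4-[4-(benzyloxy)benzyl]-3,5-dimethoxyphenyl}ethynyl)trimethylsilane F1. Methanolysis (K2CO3, MeOH–THF, rt) gives 2-[4-(benzyloxy)benzyl]-5-ethynyl-1,3-dimethoxybenzene F2, which is isolated and coupled with the more reactive iodide 8 at room temperature (PdCl2(PPh3)2, CuI, Et3N, THF) to give 12.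

Step 7. The cleavage may run on to the second methyl ether or stall, since the substrate reacts as a poorly soluble dianion at high temperature. The fallback differentiates the two ring A oxygens before the key step; it sets out from 2 and comes back at 15.
- BCl3 (CH2Cl2, −78 → 0 °C) cleaves only one methyl ether of 2, the one chelated to the formyl group, giving 4-formyl-3-hydroxy-5-methoxyphenyl trifluoromethanesulfonate F3.
- Benzylation (BnBr, K2CO3, DMF, rt) gives 3-(benzyloxy)-4-formyl-5-methoxyphenyl trifluoromethanesulfonate F4.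
- Addition of Grignard reagent 4 as in step 2 gives 3-(benzyloxy)-4-{[4-(benzyloxy)phenyl](hydroxy)methyl}-5-methoxyphenyl trifluoromethanesulfonate F5 (racemic).
- Et3SiH/TFA as in step 3 gives 3-(benzyloxy)-4-[4-(benzyloxy)benzyl]-5-methoxyphenyl trifluoromethanesulfonate F6.
- The one-pot coupling of step 5 with 8 and 9 (through 10 and 11) gives 1-(benzyloxy)-2-[4-(benzyloxy)benzyl]-5-{[2-(benzyloxy)phenyl]ethynyl}-3-methoxybenzene F7.
- Hydrogenation as in step 6 passes through 1-(benzyloxy)-2-[4-(benzyloxy)benzyl]-5-{2-[2-(benzyloxy)phenyl]ethyl}-3-methoxybenzene F8 and removes all three benzyl groups, giving 15 directly without any demethylation.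

Step 2. The Grignard reagent may attack the sulfonyl sulfur, with loss of the triflate, or add sluggishly to the di-ortho-substituted aldehyde. The fallback installs the triflate only after the carbon–carbon bond is made; it sets out from 1 and comes back at 6.
- Silylation of 1 (TBSCl, imidazole, DMF, rt) gives 4-{[tert-butyl(dimethyl)silyl]oxy}-2,6-dimethoxybenzaldehyde F9.
- Addition of 4 (THF, 0 °C) gives [4-(benzyloxy)phenyl](4-{[tert-butyl(dimethyl)silyl]oxy}-2,6-dimethoxyphenyl)methanol F10 (racemic).
- Et3SiH/TFA (CH2Cl2, 0 °C) gives {4-[4-(benzyloxy)benzyl]-3,5-dimethoxyphenoxy}(tert-butyl)dimethylsilane F11.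
- TBAF (THF, 0 °C) gives 4-[4-(benzyloxy)benzyl]-3,5-dimethoxyphenol F12; any silyl ether already lost in the acidic reduction converges on the same phenol.
- Triflation as in step 1 (Tf2O, pyridine, CH2Cl2, 0 °C) gives 6.

Further compounds
F1 | step 5 | ({4-[4-(benzyloxy)benzyl]-3,5-dimethoxyphenyl}ethynyl)trimethylsilane | COc1cc(C#C[Si](C)(C)C)cc(OC)c1Cc1ccc(OCc2ccccc2)cc1
F2 | step 5 | 2-[4-(benzyloxy)benzyl]-5-ethynyl-1,3-dimethoxybenzene | COc1cc(C#C)cc(OC)c1Cc1ccc(OCc2ccccc2)cc1
F3 | step 7 | 4-formyl-3-hydroxy-5-methoxyphenyl trifluoromethanesulfonate | COc1cc(OS(=O)(=O)C(F)(F)F)cc(O)c1C=O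
F4 | step 7 | 3-(benzyloxy)-4-formyl-5-methoxyphenyl trifluoromethanesulfonate | COc1cc(OS(=O)(=O)C(F)(F)F)cc(OCc2ccccc2)c1C=O
F5 | step 7 | 3-(benzyloxy)-4-{[4-(benzyloxy)phenyl](hydroxy)methyl}-5-methoxyphenyl trifluoromethanesulfonate (racemic) | COc1cc(OS(=O)(=O)C(F)(F)F)cc(OCc2ccccc2)c1C(O)c1ccc(OCc2ccccc2)cc1
F6 | step 7 | 3-(benzyloxy)-4-[4-(benzyloxy)benzyl]-5-methoxyphenyl trifluoromethanesulfonate | COc1cc(OS(=O)(=O)C(F)(F)F)cc(OCc2ccccc2)c1Cc1ccc(OCc2ccccc2)cc1
F7 | step 7 | 1-(benzyloxy)-2-[4-(benzyloxy)benzyl]-5-{[2-(benzyloxy)phenyl]ethynyl}-3-methoxybenzene | COc1cc(C#Cc2ccccc2OCc2ccccc2)cc(OCc2ccccc2)c1Cc1ccc(OCc2ccccc2)cc1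
F8 | step 7 | 1-(benzyloxy)-2-[4-(benzyloxy)benzyl]-5-{2-[2-(benzyloxy)phenyl]ethyl}-3-methoxybenzene | COc1cc(CCc2ccccc2OCc2ccccc2)cc(OCc2ccccc2)c1Cc1ccc(OCc2ccccc2)cc1
F9 | step 2 | 4-{[tert-butyl(dimethyl)silyl]oxy}-2,6-dimethoxybenzaldehyde | COc1cc(O[Si](C)(C)C(C)(C)C)cc(OC)c1C=O
F10 | step 2 | [4-(benzyloxy)phenyl](4-{[tert-butyl(dimethyl)silyl]oxy}-2,6-dimethoxyphenyl)methanol (racemic) | COc1cc(O[Si](C)(C)C(C)(C)C)cc(OC)c1C(O)c1ccc(OCc2ccccc2)cc1
F11 | step 2 | {4-[4-(benzyloxy)benzyl]-3,5-dimethoxyphenoxy}(tert-butyl)dimethylsilane | COc1cc(O[Si](C)(C)C(C)(C)C)cc(OC)c1Cc1ccc(OCc2ccccc2)cc1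
F12 | step 2 | 4-[4-(benzyloxy)benzyl]-3,5-dimethoxyphenol | COc1cc(O)cc(OC)c1Cc1ccc(OCc2ccccc2)cc1
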